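## The problem

The target is a flavone (4H-chromen-4-one) with three contiguous ring A substituents: a chelated hydroxyl at C5, a 3-methyl-2-oxobutyl chain at C6 and a methoxyl at C7. Ring C carries a prenyl group at C3, and ring B is a 2',4'-dihydroxyphenyl group joined through C1' to C2. There is no stereocentre, so the task is one of regiochemistry. The ketone chain must sit at C6 and not C8, the two ring A oxygens must be told apart, and the ring B oxygens must lie ortho and para to the C2–C1' bond. Three groups will not survive rough treatment: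

- the trisubstituted prenyl alkene (strong acid, electrophiles, hydrogenation);
- the free resorcinol (oxidants);
- the β-aryl ketone, whose benzylic methylene is enolisable and which, next to a free C5 hydroxyl, can cyclodehydrate to a furan.

Because the C3 prenyl and C2 aryl groups flank each other, ring C is best closed with the prenyl chain already in place. Ring A becomes simple because a 4-substituted 3,5-dimethoxyphenol has two equivalent ortho positions: acylation at either gives only the C6 isomer, and the C5 methoxyl is later singled out by its peri relation to the C4 carbonyl. The feature that makes the key step possible is the placement of the ring B oxygens at C2' and C4' relative to C1'. That is the pattern a 1,1,3-trioxygenated butadiene lays down on adding across an alkyne held on C2, and the alkyne is polarised through C2=C3 by the C4 carbonyl so that its terminus (the future C6') is the electrophilic end.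

## Retrosynthesis

**30 ⇒ 29.** The O–CH3 bond at C5 is cut last. Both ring A oxygens are carried as methyl ethers because the symmetric phenol 1 is the cheapest source of ring A and its symmetry fixes C6. Only the C5 ether is peri to C4=O, so chelation should single it out. A separately protected C5 oxygen would destroy that symmetry. The forward step must spare the C7 methoxyl, the prenyl alkene and the ketone.

**29 ⇒ 22 + 26 (key).** The bonds C1'–C2' and C5'–C6' are cut, which removes ring B entirely. The neighbouring cut, C2–C1' by cross-coupling, would need a doubly protected ring B partner and a deprotection. Here ring B grows from the four carbons of diene 26 and arrives as the free resorcinol. The acidic work-up that aromatises adduct 27 to flavone 28 also opens the ketal, giving 29. Precursor 22 is simpler by one ring and two phenols. The forward reaction must be regioselective and the vinylogous ynone must be reactive enough.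

**22 ⇒ 21 ⇒ 19 + 20 ⇒ 17.** The C2–C(sp) bond is cut (Sonogashira coupling of iodide 19 with alkyne 20, then desilylation), and then the C2–I bond (zincation of 17 and iodinolysis). Building the alkyne into a ring C closure was rejected because a diketone or ynone bearing a second alkyne has several competing cyclisation modes. Chromone 17 has only one ring C–H bond, so the metalation site is not in doubt.

**17 ⇒ 15.** The O1–C2 and C2–C3 bonds are cut and C2 is supplied as a one-carbon unit. The prenyl group is carried in the acyl chain of ketone 15, so it is at C3 when ring C closes. Later C3 allylation of a chromone with a prenyl electrophile would raise the linear-versus-branched question. The forward step needs a neutral medium because of the ketal.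

**15 ⇒ 14 ⇒ 8 + 12; 12 ⇒ 9 + 10.** The aryl–acyl bond is cut. Friedel–Crafts acylation is excluded by the alkene of the acyl chain and by the ketal, so the bond is made from aryllithium 13 (bromine–lithium exchange on 8) and Weinreb amide 12. Amide 12 comes in one step from acetamide 9 and prenyl bromide 10. Either ortho position of the phenol leads to the same product.

**8 ⇒ 7 ⇒ 6 ⇒ 5 ⇒ 2 + 3; 2 ⇒ 1.** The aryl–CH2 bond between the two methoxyls is cut. Silyl ether 2 is lithiated at the only doubly activated position and opens epoxide 3. Oxidation of carbinol 5 and ketalisation of 6 give 7, and bromination at one of two equivalent positions gives 8. The bulky silyl group keeps lithiation away from its own ortho positions.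

**26 ⇒ 24 ⇒ 23.** The diene is made by two successive O-silylations of methyl acetoacetate 23.

## Roads not taken

**Alternative 1:** The cut takes C2 out as carbon monoxide and severs C2–C1' and C2–C3. In the forward sense the enolate of ketone 15, CO and 1-bromo-2,4-bis(methoxymethoxy)benzene (A2) would be joined under Pd(OAc)2 (divalent palladium, reduced in situ to zerovalent palladium) with a wide-bite-angle bisphosphine. The product would be the 2-prenyl-1,3-diketone A1 (racemic, enolisable), and acid would then close ring C and remove the MOM groups and the ketal.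

- Merits: it is the most convergent plan, carbonylative α-arylation of ketones is a known reaction class, and from 15 it would reach 29 in two steps where the chosen route needs five plus two for the diene.
- Weak points: the enolate forms at a methylene carbon that already bears the homoprenyl chain and sits on a 2,6-disubstituted aryl ketone. The aroylpalladium intermediate therefore meets a hindered carbon nucleophile beside an unhindered phenoxide, which invites O-aroylation. The electron-rich, ortho-oxygenated bromide A2 is slow in oxidative addition. Ring B needs two protecting groups whose acid removal must spare the prenyl alkene.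
- Comparison: in step count this road is clearly better. The chosen plan sets against it a ring B that needs no protecting group and a C2–C1' bond that is never made by an organometallic step at a congested centre. Both roads also share ketone 15, so the carbonylative union stays available if the cycloaddition fails.

**Alternative 2:** The cut dismantles ring A (C8–C8a, C5–C6, C7–C8, C4a–C5) and leaves a 4-pyranone. Irradiating pyranonyl diazoketone A4 with 1-methoxyalkyne A5 would start a Wolff rearrangement to a vinylketene. A [2+2] cycloaddition with the ynol ether, four-electron opening of the cyclobutenone and six-electron closure would then give flavone A3.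

- Merits: the C5 hydroxyl emerges free and already distinguished from the C7 methoxyl, the ynol ether polarity fixes the ring A substitution, and no final demethylation is needed.
- Weak points: A4 is a fully substituted 2-aryl-3-prenyl-4-pyranone carrying a diazoacetyl group, and its synthesis would be longer than the whole of ring A in the chosen route. Photolysis beside a pyranone chromophore and a prenyl alkene invites competing photochemistry. A5 must be prepared. A3 still needs desilylation, oxidation of a carbinol next to an electron-rich phenol, and MOM removal.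
- Comparison: it is better in one respect, since it avoids the BCl3 step that is among the risks of the chosen plan. Against that the chosen plan sets a ring A made from a commercial phenol whose symmetry fixes the regiochemistry, far fewer steps, and no photochemical step on a polyfunctional substrate.

**Alternative 3:** The cut takes C4 out as carbon monoxide and severs C4a–C4, C4–C3 and O1–C2. Iodophenol A7 (two steps from 7 by desilylation and iodination), CO and arylacetylene A8 would combine under PdCl2(PPh3)2 (divalent palladium, reduced in situ to zerovalent palladium) and diethylamine. The intermediate ynone would close to the 3-unsubstituted flavone A6.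

- Merits: it is short and convergent, forms ring C in one step, needs no aryl ketone and no C2 functionalisation, and is a known reaction class.
- Weak points: A6 has nothing at C3. The prenyl group would have to be added afterwards at a carbon flanked by the carbonyl and the ortho-substituted ring B, by halogenation or metalation and then allylation with its linear-versus-branched ambiguity. The ynone can close in the 5-exo sense to an aurone instead of 6-endo. The iodine of A7 is flanked by OH and OMe on an electron-rich ring. Ring B again needs MOM groups.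
- Comparison: up to the flavone nucleus this road is shorter than the chosen one. Once C3 prenylation and deprotection are counted the advantage is largely spent, whereas the chosen plan has the prenyl chain in place from ketone 15 onward and an unprotected ring B.

Key step: step 15

Assumption: the target has no stereocentre, so racemic epoxide 3 is used; the carbinol centre of 5 is erased in step 3 and the C2' centre of adduct 27 on aromatisation.

## Route

Step 1
Reactants: 1 3,5-dimethoxyphenol
Product: 2 (3,5-dimethoxyphenoxy)triisopropylsilane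
Conditions: TIPSCl, imidazole, DMF, rt
Reagents that add atoms: triisopropylsilyl chloride, CC(C)[Si](Cl)(C(C)C)C(C)C
Why: Standard silylation of a phenol; the bulky, weakly coordinating silyl ether does not direct ortho-lithiation and shields its own ortho positions.

Step 2
Reactants: 2 (3,5-dimethoxyphenoxy)triisopropylsilane; 3 2-isopropyloxirane (racemic)
Product: 5 1-[2,6-dimethoxy-4-(triisopropylsilyloxy)phenyl]-3-methylbutan-2-ol (racemic), via aryllithium 4 (not isolated)
Conditions: n-BuLi, THF, 0 °C to rt; then BF3·OEt2, 3, −78 °C
Reagents that add atoms: none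
Why: Directed ortho-metalation should occur at the carbon flanked by both methoxyls, and BF3-promoted epoxide opening by the aryllithium takes place at the unsubstituted CH2 carbon; the new carbinol centre is racemic and is removed in step 3.

Step 3
Reactants: 5 1-[2,6-dimethoxy-4-(triisopropylsilyloxy)phenyl]-3-methylbutan-2-ol
Product: 6 1-[2,6-dimethoxy-4-(triisopropylsilyloxy)phenyl]-3-methylbutan-2-one
Conditions: Dess–Martin periodinane, CH2Cl2, rt
Reagents that add atoms: none
Why: Dess–Martin oxidation of a secondary alcohol under near-neutral conditions; the aryl silyl ether and the electron-rich ring are not affected.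

Step 4
Reactants: 6 1-[2,6-dimethoxy-4-(triisopropylsilyloxy)phenyl]-3-methylbutan-2-one
Product: 7 2-{[2,6-dimethoxy-4-(triisopropylsilyloxy)phenyl]methyl}-2-isopropyl-1,3-dioxolane
Conditions: (TMSOCH2)2, TMSOTf (cat.), CH2Cl2, −78 to −20 °C
Reagents that add atoms: 1,2-bis(trimethylsilyloxy)ethane, C[Si](C)(C)OCCO[Si](C)(C)C
Why: Noyori ketalisation, which works at low temperature for hindered ketones; it masks the enolisable ketone before the amide acetal condensation and the zincation.

Step 5
Reactants: 7 2-{[2,6-dimethoxy-4-(triisopropylsilyloxy)phenyl]methyl}-2-isopropyl-1,3-dioxolane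
Product: 8 2-{[3-bromo-2,6-dimethoxy-4-(triisopropylsilyloxy)phenyl]methyl}-2-isopropyl-1,3-dioxolane
Conditions: NBS, MeCN, −20 to 0 °C
Reagents that add atoms: N-bromosuccinimide, O=C1CCC(=O)N1Br
Why: Electrophilic aromatic bromination of a phloroglucinol triether; the two free ring positions are equivalent, so one monobromide should form, and one equivalent at low temperature limits dibromination.

Step 6
Reactants: 9 N-methoxy-N-methylacetamide; 10 prenyl bromide (1-bromo-3-methylbut-2-ene)
Product: 12 N-methoxy-N,5-dimethylhex-4-enamide, via lithium enolate 11 (not isolated)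
Conditions: LiN(iPr)2, THF, −78 °C; then 10, −78 to −20 °C
Reagents that add atoms: none
Why: Enolate alkylation of a Weinreb amide with a reactive allylic bromide; SN2 attack at the primary carbon gives the linear chain.

Step 7
Reactants: 8 2-{[3-bromo-2,6-dimethoxy-4-(triisopropylsilyloxy)phenyl]methyl}-2-isopropyl-1,3-dioxolane; 12 N-methoxy-N,5-dimethylhex-4-enamide
Product: 14 1-{2,4-dimethoxy-3-[(2-isopropyl-1,3-dioxolan-2-yl)methyl]-6-(triisopropylsilyloxy)phenyl}-5-methylhex-4-en-1-one, via aryllithium 13 (not isolated)
Conditions: t-BuLi (2 equiv), THF, −78 °C; then 12, −78 to −40 °C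
Reagents that add atoms: none
Why: Bromine–lithium exchange followed by Weinreb ketone synthesis; the chelated tetrahedral adduct prevents over-addition, and keeping the aryllithium cold suppresses O-to-C silyl migration.

Step 8
Reactants: 14 1-{2,4-dimethoxy-3-[(2-isopropyl-1,3-dioxolan-2-yl)methyl]-6-(triisopropylsilyloxy)phenyl}-5-methylhex-4-en-1-one
Product: 15 1-{6-hydroxy-2,4-dimethoxy-3-[(2-isopropyl-1,3-dioxolan-2-yl)methyl]phenyl}-5-methylhex-4-en-1-one
Conditions: Bu4NF, THF, 0 °C
Reagents that add atoms: none
Why: Fluoride cleavage of an aryl silyl ether; the ketal, the alkene and the ketone are inert, and the freed phenol is ortho to the acyl group as ring C closure requires.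

Step 9
Reactants: 15 1-{6-hydroxy-2,4-dimethoxy-3-[(2-isopropyl-1,3-dioxolan-2-yl)methyl]phenyl}-5-methylhex-4-en-1-one
Product: 17 6-[(2-isopropyl-1,3-dioxolan-2-yl)methyl]-5,7-dimethoxy-3-(3-methylbut-2-en-1-yl)-4H-chromen-4-one, via enaminone 16 (not isolated)
Conditions: Me2NCH(OMe)2, toluene, 110 °C
Reagents that add atoms: N,N-dimethylformamide dimethyl acetal, COC(OC)N(C)C
Why: Enaminone formation at the α-methylene, then 6-endo-trig addition of the phenol and loss of dimethylamine, the usual amide acetal route to 3-substituted chromones; the medium is neutral, so the ketal should survive.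

Step 10
Reactants: 17 6-[(2-isopropyl-1,3-dioxolan-2-yl)methyl]-5,7-dimethoxy-3-(3-methylbut-2-en-1-yl)-4H-chromen-4-one
Product: 19 2-iodo-6-[(2-isopropyl-1,3-dioxolan-2-yl)methyl]-5,7-dimethoxy-3-(3-methylbut-2-en-1-yl)-4H-chromen-4-one, via diorganozinc 18 (not isolated)
Conditions: TMP2Zn·2MgCl2·2LiCl, THF, −30 °C to rt; then I2, 0 °C
Reagents that add atoms: iodine, II
Why: Zincation of a chromone at C2 by a hindered zinc amide, with MgCl2 on the carbonyl acidifying C2–H, followed by iodinolysis; C3 is blocked and the only other acidic site is masked as the ketal.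

Step 11
Reactants: 19 2-iodo-6-[(2-isopropyl-1,3-dioxolan-2-yl)methyl]-5,7-dimethoxy-3-(3-methylbut-2-en-1-yl)-4H-chromen-4-one; 20 ethynyltrimethylsilane
Product: 21 6-[(2-isopropyl-1,3-dioxolan-2-yl)methyl]-5,7-dimethoxy-3-(3-methylbut-2-en-1-yl)-2-[(trimethylsilyl)ethynyl]-4H-chromen-4-one
Conditions: PdCl2(PPh3)2, CuI, Et3N, THF, rt
Reagents that add atoms: none
Why: Sonogashira coupling; the C2–I bond is a vinylogous acyl iodide and should add readily to the zerovalent palladium formed from the divalent palladium precatalyst, and a tertiary amine avoids addition–elimination at C2.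

Step 12
Reactants: 21 6-[(2-isopropyl-1,3-dioxolan-2-yl)methyl]-5,7-dimethoxy-3-(3-methylbut-2-en-1-yl)-2-[(trimethylsilyl)ethynyl]-4H-chromen-4-one
Product: 22 2-ethynyl-6-[(2-isopropyl-1,3-dioxolan-2-yl)methyl]-5,7-dimethoxy-3-(3-methylbut-2-en-1-yl)-4H-chromen-4-one
Conditions: K2CO3 (cat.), MeOH/THF, 0 °C
Reagents that add atoms: none
Why: Base-catalysed methanolysis of the C(sp)–Si bond; a short reaction time in the cold is chosen to limit conjugate addition to the ynenone.

Step 13
Reactants: 23 methyl acetoacetate
Product: 24 methyl (E)-3-(trimethylsilyloxy)but-2-enoate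
Conditions: TMSCl, Et3N, hexane, rt
Reagents that add atoms: chlorotrimethylsilane, C[Si](C)(C)Cl
Why: O-silylation of the β-keto ester enol; the alkene geometry does not matter for the next step.

Step 14
Reactants: 24 methyl (E)-3-(trimethylsilyloxy)but-2-enoate
Product: 26 (Z)-1-methoxy-1,3-bis(trimethylsilyloxy)buta-1,3-diene, via lithium dienolate 25 (not isolated)
Conditions: LiN(iPr)2, THF, −78 °C; then TMSCl, −78 °C to rt
Reagents that add atoms: chlorotrimethylsilane, C[Si](C)(C)Cl
Why: γ-Deprotonation of the silyloxy enoate and O-silylation of the dienolate, the standard preparation of this diene.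

Step 15
Reactants: 22 2-ethynyl-6-[(2-isopropyl-1,3-dioxolan-2-yl)methyl]-5,7-dimethoxy-3-(3-methylbut-2-en-1-yl)-4H-chromen-4-one; 26 (Z)-1-methoxy-1,3-bis(trimethylsilyloxy)buta-1,3-diene
Product: 29 2-(2,4-dihydroxyphenyl)-5,7-dimethoxy-6-(3-methyl-2-oxobutyl)-3-(3-methylbut-2-en-1-yl)-4H-chromen-4-one, via cycloadduct 27 (not isolated), via dioxolane flavone 28 (not isolated)
Conditions: 26 (3 equiv), toluene, 100 °C, sealed tube; then 1 M HCl, THF, rt
Reagents that add atoms: water, O
Why: Proposed new method: the ethynyl group of 22 is conjugated through C2=C3 to the C4 carbonyl, a vinylogous ynone whose terminal carbon is the electrophilic end, so the electron-rich diene 26 should add in a normal-electron-demand, strongly asynchronous [4+2] cycloaddition in which its unsubstituted CH2 terminus bonds to that terminal carbon (C5'–C6') and its ketene acetal carbon bonds to the carbon held on C2 (C1'–C2'). The closest known reaction type is the Diels–Alder reaction of 1,1,3-trioxygenated butadienes with acetylenic ketones and esters, which gives resorcinol derivatives after loss of an alkoxy group; what is new is that the activation reaches the alkyne only through the intervening C2=C3 bond. Ring B closes as a six-membered carbocycle in an intermolecular [4+2] event with both partners reacting suprafacially, and a stepwise course (conjugate addition at the alkyne terminus, then closure of the allenolate carbon onto the silyloxycarbenium carbon) would lead to the same adduct 27. Adduct 27 is a cyclohexa-1,4-diene whose C2' bears a mixed methyl silyl ketal; aqueous HCl expels methanol and cleaves both silyl groups to give the aromatic resorcinol 28, and the same acid then hydrolyses the dioxolane to ketone 29. No stereocentre remains, since the C2' centre of 27 is lost on aromatisation. The step needs regioselectivity (oxygens at C2' and C4', hydrogen at C6'), which is secured by pairing the nucleophilic diene terminus with the conjugate position of the alkyne, the sense that the ortho and para rules also predict for a diene with donors at C1 and C3. It also needs chemoselectivity for the alkyne, which is secured because the C2=C3 bond is tetrasubstituted and the prenyl alkene is unactivated.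

Step 16
Reactants: 29 2-(2,4-dihydroxyphenyl)-5,7-dimethoxy-6-(3-methyl-2-oxobutyl)-3-(3-methylbut-2-en-1-yl)-4H-chromen-4-one
Product: 30 2-(2,4-dihydroxyphenyl)-5-hydroxy-7-methoxy-6-(3-methyl-2-oxobutyl)-3-(3-methylbut-2-en-1-yl)-4H-chromen-4-one (CNP0291994.0)
Conditions: BCl3, CH2Cl2, −78 to −20 °C; then H2O
Reagents that add atoms: none
Why: Chelation-controlled demethylation of the peri methoxyl: BCl3 binds the C4 carbonyl and the C5 oxygen in a six-membered chelate and chloride removes that methyl group, while the C7 methoxyl has no such assistance and should survive in the cold.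

## Compound list

1 | 3,5-dimethoxyphenol | COc1cc(O)cc(OC)c1 | starting material
2 | (3,5-dimethoxyphenoxy)triisopropylsilane | COc1cc(OC)cc(O[Si](C(C)C)(C(C)C)C(C)C)c1 | intermediate
3 | 2-isopropyloxirane (racemic) | CC(C)C1CO1 | starting material
4 | [2,6-dimethoxy-4-(triisopropylsilyloxy)phenyl]lithium (not isolated) | [Li]c1c(OC)cc(O[Si](C(C)C)(C(C)C)C(C)C)cc1OC | intermediate
5 | 1-[2,6-dimethoxy-4-(triisopropylsilyloxy)phenyl]-3-methylbutan-2-ol (racemic) | COc1cc(O[Si](C(C)C)(C(C)C)C(C)C)cc(OC)c1CC(O)C(C)C | intermediate
6 | 1-[2,6-dimethoxy-4-(triisopropylsilyloxy)phenyl]-3-methylbutan-2-one | COc1cc(O[Si](C(C)C)(C(C)C)C(C)C)cc(OC)c1CC(=O)C(C)C | intermediate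
7 | 2-{[2,6-dimethoxy-4-(triisopropylsilyloxy)phenyl]methyl}-2-isopropyl-1,3-dioxolane | COc1cc(O[Si](C(C)C)(C(C)C)C(C)C)cc(OC)c1CC1(C(C)C)OCCO1 | intermediate
8 | 2-{[3-bromo-2,6-dimethoxy-4-(triisopropylsilyloxy)phenyl]methyl}-2-isopropyl-1,3-dioxolane | COc1cc(O[Si](C(C)C)(C(C)C)C(C)C)c(Br)c(OC)c1CC1(C(C)C)OCCO1 | intermediate
9 | N-methoxy-N-methylacetamide | CON(C)C(C)=O | starting material
10 | prenyl bromide (1-bromo-3-methylbut-2-ene) | CC(C)=CCBr | starting material
11 | lithium enolate of N-methoxy-N-methylacetamide (not isolated) | [Li]OC(=C)N(C)OC | intermediate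
12 | N-methoxy-N,5-dimethylhex-4-enamide | CON(C)C(=O)CCC=C(C)C | intermediate
13 | {2,4-dimethoxy-3-[(2-isopropyl-1,3-dioxolan-2-yl)methyl]-6-(triisopropylsilyloxy)phenyl}lithium (not isolated) | COc1cc(O[Si](C(C)C)(C(C)C)C(C)C)c([Li])c(OC)c1CC1(C(C)C)OCCO1 | intermediate
14 | 1-{2,4-dimethoxy-3-[(2-isopropyl-1,3-dioxolan-2-yl)methyl]-6-(triisopropylsilyloxy)phenyl}-5-methylhex-4-en-1-one | COc1cc(O[Si](C(C)C)(C(C)C)C(C)C)c(C(=O)CCC=C(C)C)c(OC)c1CC1(C(C)C)OCCO1 | intermediate
15 | 1-{6-hydroxy-2,4-dimethoxy-3-[(2-isopropyl-1,3-dioxolan-2-yl)methyl]phenyl}-5-methylhex-4-en-1-one | COc1cc(O)c(C(=O)CCC=C(C)C)c(OC)c1CC1(C(C)C)OCCO1 | intermediate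
16 | (E)-2-[(dimethylamino)methylidene]-1-{6-hydroxy-2,4-dimethoxy-3-[(2-isopropyl-1,3-dioxolan-2-yl)methyl]phenyl}-5-methylhex-4-en-1-one (not isolated) | COc1cc(O)c(C(=O)/C(CC=C(C)C)=C/N(C)C)c(OC)c1CC1(C(C)C)OCCO1 | intermediate
17 | 6-[(2-isopropyl-1,3-dioxolan-2-yl)methyl]-5,7-dimethoxy-3-(3-methylbut-2-en-1-yl)-4H-chromen-4-one | COc1cc2occ(CC=C(C)C)c(=O)c2c(OC)c1CC1(C(C)C)OCCO1 | intermediate
18 | bis{6-[(2-isopropyl-1,3-dioxolan-2-yl)methyl]-5,7-dimethoxy-3-(3-methylbut-2-en-1-yl)-4-oxo-4H-chromen-2-yl}zinc, as its MgCl2/LiCl complex (not isolated) | COc1cc2oc([Zn]c3oc4cc(OC)c(CC5(C(C)C)OCCO5)c(OC)c4c(=O)c3CC=C(C)C)c(CC=C(C)C)c(=O)c2c(OC)c1CC1(C(C)C)OCCO1 | intermediate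
19 | 2-iodo-6-[(2-isopropyl-1,3-dioxolan-2-yl)methyl]-5,7-dimethoxy-3-(3-methylbut-2-en-1-yl)-4H-chromen-4-one | COc1cc2oc(I)c(CC=C(C)C)c(=O)c2c(OC)c1CC1(C(C)C)OCCO1 | intermediate
20 | ethynyltrimethylsilane | C#C[Si](C)(C)C | starting material
21 | 6-[(2-isopropyl-1,3-dioxolan-2-yl)methyl]-5,7-dimethoxy-3-(3-methylbut-2-en-1-yl)-2-[(trimethylsilyl)ethynyl]-4H-chromen-4-one | COc1cc2oc(C#C[Si](C)(C)C)c(CC=C(C)C)c(=O)c2c(OC)c1CC1(C(C)C)OCCO1 | intermediate
22 | 2-ethynyl-6-[(2-isopropyl-1,3-dioxolan-2-yl)methyl]-5,7-dimethoxy-3-(3-methylbut-2-en-1-yl)-4H-chromen-4-one | COc1cc2oc(C#C)c(CC=C(C)C)c(=O)c2c(OC)c1CC1(C(C)C)OCCO1 | intermediate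
23 | methyl acetoacetate | COC(=O)CC(C)=O | starting material
24 | methyl (E)-3-(trimethylsilyloxy)but-2-enoate | COC(=O)/C=C(\C)O[Si](C)(C)C | intermediate
25 | lithium dienolate of 24, lithium 1-methoxy-3-(trimethylsilyloxy)buta-1,3-dien-1-olate (not isolated) | CO/C(O[Li])=C/C(=C)O[Si](C)(C)C | intermediate
26 | (Z)-1-methoxy-1,3-bis(trimethylsilyloxy)buta-1,3-diene | CO/C(O[Si](C)(C)C)=C/C(=C)O[Si](C)(C)C | intermediate
27 | 2-[6-methoxy-4,6-bis(trimethylsilyloxy)cyclohexa-1,4-dien-1-yl]-6-[(2-isopropyl-1,3-dioxolan-2-yl)methyl]-5,7-dimethoxy-3-(3-methylbut-2-en-1-yl)-4H-chromen-4-one (racemic at the ketal carbon; not isolated) | COc1cc2oc(C3=CCC(O[Si](C)(C)C)=CC3(OC)O[Si](C)(C)C)c(CC=C(C)C)c(=O)c2c(OC)c1CC1(C(C)C)OCCO1 | intermediate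
28 | 2-(2,4-dihydroxyphenyl)-6-[(2-isopropyl-1,3-dioxolan-2-yl)methyl]-5,7-dimethoxy-3-(3-methylbut-2-en-1-yl)-4H-chromen-4-one (not isolated) | COc1cc2oc(-c3ccc(O)cc3O)c(CC=C(C)C)c(=O)c2c(OC)c1CC1(C(C)C)OCCO1 | intermediate
29 | 2-(2,4-dihydroxyphenyl)-5,7-dimethoxy-6-(3-methyl-2-oxobutyl)-3-(3-methylbut-2-en-1-yl)-4H-chromen-4-one | COc1cc2oc(-c3ccc(O)cc3O)c(CC=C(C)C)c(=O)c2c(OC)c1CC(=O)C(C)C | intermediate
30 | 2-(2,4-dihydroxyphenyl)-5-hydroxy-7-methoxy-6-(3-methyl-2-oxobutyl)-3-(3-methylbut-2-en-1-yl)-4H-chromen-4-one (CNP0291994.0) | COc1cc2oc(-c3ccc(O)cc3O)c(CC=C(C)C)c(=O)c2c(O)c1CC(=O)C(C)C | target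

## Step count and risks

Total step count: 16. Longest linear sequence: 13 steps (steps 1–5, 7–12, 15, 16). Side branches: step 6 (amide 12) and steps 13–14 (diene 26).

Steps least certain to work:

**Step 15 (key step; the one proposed new method).** The vinylogous activation of the alkyne may be too weak. The diene would then be lost to thermal silyl migration, hydrolysis or oligomerisation before it cycloadds, or it would add as a simple carbon nucleophile without closing the ring. Erosion of regiocontrol is the lesser concern. The fallback uses known chemistry and sets out from 17. The zinc reagent 18 of step 10 is not iodinated but is cross-coupled in a Negishi reaction (Pd(OAc)2, SPhos, THF, 50 °C) with 1-bromo-2,4-bis(methoxymethoxy)benzene F1, itself made from 4-bromoresorcinol, MOMCl and i-Pr2NEt. This gives 2-[2,4-bis(methoxymethoxy)phenyl]-6-[(2-isopropyl-1,3-dioxolan-2-yl)methyl]-5,7-dimethoxy-3-prenylchromone F2. Aqueous HCl in MeOH/THF at 40 °C then removes both MOM groups and the dioxolane, and the route is rejoined at 29.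

**Step 16.** HCl released when BCl3 borylates the free phenols may add to the prenyl alkene. Prolonged Lewis acid exposure may also cyclodehydrate the ketone chain onto the freed C5 oxygen or begin to cleave the C7 ether. The fallback sets out from 29. Acetylation (Ac2O, pyridine) gives the 2',4'-diacetate F3. BCl3 at −78 °C then acts on a substrate without free phenols and gives the 5-hydroxy diacetate F4. Mild methanolysis (K2CO3, MeOH, 0 °C) removes the acetates and returns to 30.

**Step 9.** Condensation at the α-methylene may stall, because that carbon already bears the homoprenyl chain and the aryl ketone is twisted by its two ortho substituents. O-methylation of the phenol by the acetal may then compete. The fallback sets out from 15. Claisen formylation (NaH, ethyl formate, THF, 0 °C to rt) gives the hemiacetal 2-hydroxy-6-[(2-isopropyl-1,3-dioxolan-2-yl)methyl]-5,7-dimethoxy-3-prenylchroman-4-one F5. Dehydration with MsCl and Et3N returns to 17.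

**Step 7.** Addition of the doubly ortho-substituted aryllithium to the amide may be slow, which allows α-deprotonation of the amide and, on warming, O-to-C silyl migration. The fallback sets out from 8. Amide 12 is reduced with i-Bu2AlH (THF, −78 °C) to 5-methylhex-4-enal F6. This more electrophilic partner is added to aryllithium 13 at −78 °C to give the carbinol 1-{2,4-dimethoxy-3-[(2-isopropyl-1,3-dioxolan-2-yl)methyl]-6-(triisopropylsilyloxy)phenyl}-5-methylhex-4-en-1-ol F7. Dess–Martin oxidation returns to 14.

**Step 12.** Methoxide or methanol may add in conjugate fashion to the ynenone, or the terminal alkyne may oligomerise under base during desilylation. The fallback sets out from 19. Negishi coupling with ethynylzinc bromide (from ethynylmagnesium bromide and ZnBr2; Pd(PPh3)4, THF, rt) installs the unprotected ethynyl group directly and rejoins the route at 22. It bypasses 21 and makes no new compound (F0).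

## Further compounds

F1 | step 15 | 1-bromo-2,4-bis(methoxymethoxy)benzene | COCOc1ccc(Br)c(OCOC)c1
F2 | step 15 | 2-[2,4-bis(methoxymethoxy)phenyl]-6-[(2-isopropyl-1,3-dioxolan-2-yl)methyl]-5,7-dimethoxy-3-(3-methylbut-2-en-1-yl)-4H-chromen-4-one | COc1cc2oc(-c3ccc(OCOC)cc3OCOC)c(CC=C(C)C)c(=O)c2c(OC)c1CC1(C(C)C)OCCO1
F3 | step 16 | 4-[5,7-dimethoxy-6-(3-methyl-2-oxobutyl)-3-(3-methylbut-2-en-1-yl)-4-oxo-4H-chromen-2-yl]-1,3-phenylene diacetate | COc1cc2oc(-c3ccc(OC(C)=O)cc3OC(C)=O)c(CC=C(C)C)c(=O)c2c(OC)c1CC(=O)C(C)C
F4 | step 16 | 4-[5-hydroxy-7-methoxy-6-(3-methyl-2-oxobutyl)-3-(3-methylbut-2-en-1-yl)-4-oxo-4H-chromen-2-yl]-1,3-phenylene diacetate | COc1cc2oc(-c3ccc(OC(C)=O)cc3OC(C)=O)c(CC=C(C)C)c(=O)c2c(O)c1CC(=O)C(C)C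
F5 | step 9 | 2-hydroxy-6-[(2-isopropyl-1,3-dioxolan-2-yl)methyl]-5,7-dimethoxy-3-(3-methylbut-2-en-1-yl)chroman-4-one (racemic, mixture of diastereomers) | COc1cc2OC(O)C(CC=C(C)C)C(=O)c2c(OC)c1CC1(C(C)C)OCCO1
F6 | step 7 | 5-methylhex-4-enal | CC(C)=CCCC=O
F7 | step 7 | 1-{2,4-dimethoxy-3-[(2-isopropyl-1,3-dioxolan-2-yl)methyl]-6-(triisopropylsilyloxy)phenyl}-5-methylhex-4-en-1-ol (racemic) | COc1cc(O[Si](C(C)C)(C(C)C)C(C)C)c(C(O)CCC=C(C)C)c(OC)c1CC1(C(C)C)OCCO1
F0 | step 12 | none | none
A1 | alternative 1 | 2-[2,4-bis(methoxymethoxy)benzoyl]-1-{6-hydroxy-2,4-dimethoxy-3-[(2-isopropyl-1,3-dioxolan-2-yl)methyl]phenyl}-5-methylhex-4-en-1-one (racemic) | COc1cc(O)c(C(=O)C(CC=C(C)C)C(=O)c2ccc(OCOC)cc2OCOC)c(OC)c1CC1(C(C)C)OCCO1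
A2 | alternative 1 | 1-bromo-2,4-bis(methoxymethoxy)benzene | COCOc1ccc(Br)c(OCOC)c1
A3 | alternative 2 | 2-[2,4-bis(methoxymethoxy)phenyl]-6-[2-(tert-butyldimethylsilyloxy)-3-methylbutyl]-5-hydroxy-7-methoxy-3-(3-methylbut-2-en-1-yl)-4H-chromen-4-one (racemic) | COc1cc2oc(-c3ccc(OCOC)cc3OCOC)c(CC=C(C)C)c(=O)c2c(O)c1CC(O[Si](C)(C)C(C)(C)C)C(C)C
A4 | alternative 2 | 2-[2,4-bis(methoxymethoxy)phenyl]-6-(2-diazoacetyl)-3-(3-methylbut-2-en-1-yl)-4H-pyran-4-one | [N-]=[N+]=CC(=O)c1cc(=O)c(CC=C(C)C)c(-c2ccc(OCOC)cc2OCOC)o1
A5 | alternative 2 | tert-butyl[(1-methoxy-5-methylhex-1-yn-4-yl)oxy]dimethylsilane (racemic) | COC#CCC(O[Si](C)(C)C(C)(C)C)C(C)C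
A6 | alternative 3 | 2-[2,4-bis(methoxymethoxy)phenyl]-6-[(2-isopropyl-1,3-dioxolan-2-yl)methyl]-5,7-dimethoxy-4H-chromen-4-one | COc1cc2oc(-c3ccc(OCOC)cc3OCOC)cc(=O)c2c(OC)c1CC1(C(C)C)OCCO1
A7 | alternative 3 | 2-iodo-4-[(2-isopropyl-1,3-dioxolan-2-yl)methyl]-3,5-dimethoxyphenol | COc1cc(O)c(I)c(OC)c1CC1(C(C)C)OCCO1
A8 | alternative 3 | 1-ethynyl-2,4-bis(methoxymethoxy)benzene | C#Cc1ccc(OCOC)cc1OCOC
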